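**Plan**

Locants used throughout: C1 = acetoxy carbon, C2–C3 = oxirane (methyl on C3), C4 = senecioyloxy carbon, C6=C7 = ring alkene, C10 = isopropyl-bearing carbon, C11/C12 = carbons of that branch. TBS = tert-butyldimethylsilyl.
Retrosynthesis: cut the two ester C–O bonds and two hydrogens of the isopropyl group, then the ring bond C1–C10; this opens the cyclodecene to a (6E,10E)-farnesane with a C1 aldehyde, the 2,3-epoxide, a 4-silyloxy group and a C12 allylic chloride. Then cut the epoxide oxygen, C2=C3 (C13 methyl ketone + C2 ylide), C12–Cl and C4–O, back to (E)-geranylacetone.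
Forward: the chain is completed first; the ten-membered ring is the only ring formed and closes in one intramolecular umpolung allylation; the oxirane is carried in from the acyclic stage.
Enabling feature: with the isopropyl read as isopropenyl, C1(O)–C10–C11(=C12) is a homoallylic alcohol, the retron of γ-addition of a C12-metalated 2-methylallyl unit to a C1 aldehyde. Ring atoms C1–C10 with their three methyl branches are a farnesyl chain, whose (6E)-alkene and trans-2,3-epoxide fold it for closure and whose epoxide steers the aldehyde face.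
Stereochemistry: C4 from D-proline α-aminoxylation; C2/C3 from D-(−)-tartrate Katsuki–Sharpless epoxidation; C1 and C10 together in the ring closure; 6E from geranylacetone, 2E from the Wittig step.

Key step: step 10

Remark: (E)-geranylacetone is taken as the commercial, isomerically pure 5E ketone.

Step 1
Reactants: 1 (5E)-6,10-dimethylundeca-5,9-dien-2-one ((E)-geranylacetone)
Product: 2 (3S,5E)-6,10-dimethyl-3-[(phenylamino)oxy]undeca-5,9-dien-2-one
Conditions: PhNO (added slowly), excess 1, D-proline (cat.), DMSO, rt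
Reagents that add atoms: nitrosobenzene O=Nc1ccccc1
Why: Proline-enamine α-aminoxylation (O-selective nitroso aldol), in which the more substituted (E)-enamine attacks the nitroso oxygen held by the catalyst's carboxylic acid, so that D-proline should set C4 as S (L-proline gives the R series with ketones) while the isolated alkenes are inert.

Step 2
Reactants: 2 (3S,5E)-6,10-dimethyl-3-[(phenylamino)oxy]undeca-5,9-dien-2-one
Product: 3 (3S,5E)-3-hydroxy-6,10-dimethylundeca-5,9-dien-2-one
Conditions: CuSO4·5H2O (cat.), MeOH, 0 °C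
Reagents that add atoms: none
Why: Copper-catalysed N–O cleavage of the O-alkyl-N-phenylhydroxylamine, the usual follow-up of an aminoxylation, which should leave the α-stereocenter and both alkenes untouched where hydrogenolysis would not.

Step 3
Reactants: 3 (3S,5E)-3-hydroxy-6,10-dimethylundeca-5,9-dien-2-one
Product: 4 (3S,5E)-3-(TBSO)-6,10-dimethylundeca-5,9-dien-2-one
Conditions: TBSCl, imidazole, DMF, 0 °C to rt
Reagents that add atoms: tert-butyldimethylsilyl chloride CC(C)(C)[Si](C)(C)Cl
Why: Standard silylation of a secondary alcohol under weakly basic conditions that should not enolize the α-hydroxy ketone; the silyl ether masks O4 until the senecioate is introduced.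

Step 4
Reactants: 4 (3S,5E)-3-(TBSO)-6,10-dimethylundeca-5,9-dien-2-one
Product: 5 ethyl (2E,4S,6E)-4-(TBSO)-3,7,11-trimethyldodeca-2,6,10-trienoate
Conditions: Ph3P=CHCO2Et, toluene, 100 °C
Reagents that add atoms: ethyl (triphenylphosphoranylidene)acetate CCOC(=O)C=P(c1ccccc1)(c1ccccc1)c1ccccc1
Why: Wittig olefination with a stabilized ylide, which α-silyloxy methyl ketones undergo on heating and which should place the ester trans to the branched C4 substituent (2E), the non-basic ylide leaving C4 intact.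

Step 5
Reactants: 5 ethyl (2E,4S,6E)-4-(TBSO)-3,7,11-trimethyldodeca-2,6,10-trienoate
Product: 6 ethyl (2E,4S,6E,10E)-4-(TBSO)-12-hydroxy-3,7,11-trimethyldodeca-2,6,10-trienoate
Conditions: SeO2 (cat.), t-BuOOH, salicylic acid (cat.), CH2Cl2, 0 °C to rt, stopped at partial conversion
Reagents that add atoms: tert-butyl hydroperoxide CC(C)(C)OO; selenium dioxide O=[Se]=O (catalytic oxygen carrier)
Why: Catalytic SeO2 allylic hydroxylation (ene reaction then [2,3]-sigmatropic shift) should take the (E)-methyl of the terminal, most accessible trisubstituted alkene and give the (10E)-allylic alcohol, the enoate alkene being deactivated and internal oxidation being the expected minor path.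

Step 6
Reactants: 6 ethyl (2E,4S,6E,10E)-4-(TBSO)-12-hydroxy-3,7,11-trimethyldodeca-2,6,10-trienoate
Product: 8 ethyl (2E,4S,6E,10E)-4-(TBSO)-12-chloro-3,7,11-trimethyldodeca-2,6,10-trienoate, via allylic mesylate 7 (not isolated)
Conditions: MsCl, 2,4,6-collidine, LiCl, DMF, 0 °C
Reagents that add atoms: lithium chloride [Li+].[Cl-]
Why: Mesylation and in situ SN2 displacement by chloride should convert the primary allylic alcohol to the chloride without allylic transposition or loss of the 10E geometry, with silyl ether and enoate unaffected.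

Step 7
Reactants: 8 ethyl (2E,4S,6E,10E)-4-(TBSO)-12-chloro-3,7,11-trimethyldodeca-2,6,10-trienoate
Product: 9 (2E,4S,6E,10E)-4-(TBSO)-12-chloro-3,7,11-trimethyldodeca-2,6,10-trien-1-ol
Conditions: i-Bu2AlH (DIBAL-H), CH2Cl2, −78 °C; aq. Rochelle salt
Reagents that add atoms: none
Why: 1,2-Reduction of the α,β-unsaturated ester gives the (2E)-allylic alcohol, and at −78 °C the allylic chloride and the silyl ether should not be attacked.

Step 8
Reactants: 9 (2E,4S,6E,10E)-4-(TBSO)-12-chloro-3,7,11-trimethyldodeca-2,6,10-trien-1-ol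
Product: 10 (2R,3S,4S,6E,10E)-4-(TBSO)-12-chloro-2,3-epoxy-3,7,11-trimethyldodeca-6,10-dien-1-ol
Conditions: Ti(OiPr)4 (cat.), D-(−)-diethyl tartrate (cat.), t-BuOOH, 4 Å MS, CH2Cl2, −20 °C
Reagents that add atoms: tert-butyl hydroperoxide CC(C)(C)OO
Why: Katsuki–Sharpless asymmetric epoxidation, in which only the 2,3-alkene carries the directing primary hydroxyl and the D-(−)-tartrate complex delivers oxygen to the face opposite to that taken by L-(+)-tartrate with geraniol (2S,3S), so that reagent control should set the trans-epoxide beside the existing 4S center (the 3S descriptor only reflects the priority of the silyloxy carbon).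

Step 9
Reactants: 10 (2R,3S,4S,6E,10E)-4-(TBSO)-12-chloro-2,3-epoxy-3,7,11-trimethyldodeca-6,10-dien-1-ol
Product: 11 (2S,3S,4S,6E,10E)-4-(TBSO)-12-chloro-2,3-epoxy-3,7,11-trimethyldodeca-6,10-dienal
Conditions: PhI(OAc)2, TEMPO (cat.), CH2Cl2, 0 °C to rt
Reagents that add atoms: none
Why: Oxoammonium (TEMPO/PhI(OAc)2) oxidation stops at the aldehyde, tolerates alkenes, allylic chloride and silyl ether, and should neither epimerize nor open the α,β-epoxy aldehyde.

Step 10
Reactants: 11 (2S,3S,4S,6E,10E)-4-(TBSO)-12-chloro-2,3-epoxy-3,7,11-trimethyldodeca-6,10-dienal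
Product: 13 (1R,2R,3S,4S,6E,10S)-4-(TBSO)-2,3-epoxy-3,7-dimethyl-10-(prop-1-en-2-yl)cyclodec-6-en-1-ol, via allyl(ethyl)zinc 12 (not isolated)
Conditions: PdCl2(PPh3)2 (cat.), Et2Zn, K2CO3, DMA, rt, slow addition of 11 at high dilution; aq. NH4Cl
Reagents that add atoms: none
Why: Zerovalent palladium, formed from PdCl2(PPh3)2 by Et2Zn, ionizes the allylic chloride to a π-allylpalladium chloride that transmetalates with Et2Zn to the nucleophilic allyl(ethyl)zinc 12 (the ethylpalladium chloride left behind loses ethene and its HCl is taken up by K2CO3), and 12 adds through its γ-carbon C10 to the C1 aldehyde in a closed six-membered chair (Zn–O–C1–C10–C11–C12). The closest known reaction type is the palladium-catalysed Et2Zn umpolung allylation of aldehydes, documented intramolecularly for farnesane-type ω-chloroallyl α,β-epoxy aldehydes closing ten-membered rings and mechanistically related to the Nozaki–Hiyama allylation. The cyclodecene closes by 10-exo-trig addition (SE2′ at the allyl unit), helped by the two rigid units of the tether, the (6E)-alkene and the trans-epoxide, and by slow addition at high dilution, which disfavours oligomers. C1 is controlled by the adjacent oxirane: attack on the aldehyde face anti to the C2–O bond (Felkin–Anh polar model) should give the 1,2-anti epoxy alcohol (1R). C10 is controlled by the chair inside the crown-like fold of the forming ring: with C2 equatorial and the C1 oxygen gauche to C11, closure requires the tether carbon C9 to sit cis to CH2Zn, a geometry reached by fast 1,3-metallotropic E/Z equilibration of the 2-methylallylzinc (the C11 methyl levels the two geometries), and this should give 10S. The selectivities needed are γ- over α-attack (α would give a twelve-membered ring), secured by the cyclic transition state, and addition to the aldehyde in the presence of oxirane and silyl ether, secured by the low basicity of allylzinc and the slow uncatalysed ethyl transfer from Et2Zn.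

Step 11
Reactants: 13 (1R,2R,3S,4S,6E,10S)-4-(TBSO)-2,3-epoxy-3,7-dimethyl-10-(prop-1-en-2-yl)cyclodec-6-en-1-ol
Product: 14 (1R,2R,3S,4S,6E,10S)-4-(TBSO)-2,3-epoxy-3,7-dimethyl-10-(propan-2-yl)cyclodec-6-en-1-ol
Conditions: H2 (1 atm), RhCl(PPh3)3 (cat.), benzene, rt
Reagents that add atoms: none
Why: Homogeneous hydrogenation with RhCl(PPh3)3 should reduce the unhindered 1,1-disubstituted alkene much faster than the trisubstituted ring alkene, creates no stereocenter, and is non-acidic, so transannular epoxide–alkene cyclization is avoided.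

Step 12
Reactants: 14 (1R,2R,3S,4S,6E,10S)-4-(TBSO)-2,3-epoxy-3,7-dimethyl-10-(propan-2-yl)cyclodec-6-en-1-ol
Product: 15 (1R,2R,3S,4S,6E,10S)-4-(TBSO)-2,3-epoxy-3,7-dimethyl-10-(propan-2-yl)cyclodec-6-en-1-yl acetate
Conditions: Ac2O, pyridine, DMAP (cat.), CH2Cl2, rt
Reagents that add atoms: acetic anhydride CC(=O)OC(C)=O
Why: DMAP-catalysed O-acylation of the secondary C1 hydroxyl, which does not touch the C1 configuration and runs under basic conditions that spare oxirane and silyl ether.

Step 13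
Reactants: 15 (1R,2R,3S,4S,6E,10S)-4-(TBSO)-2,3-epoxy-3,7-dimethyl-10-(propan-2-yl)cyclodec-6-en-1-yl acetate
Product: 16 (1R,2R,3R,4S,6E,10S)-2,3-epoxy-4-hydroxy-3,7-dimethyl-10-(propan-2-yl)cyclodec-6-en-1-yl acetate
Conditions: Bu4NF, AcOH, THF, 0 °C to rt
Reagents that add atoms: none
Why: Fluoride-mediated silyl ether cleavage buffered with acetic acid frees O4 without acid-induced transannular cyclization, and the buffered medium should neither move the C1 acetate (the two oxygens lie on opposite faces of the trans-epoxide) nor allow Payne rearrangement, which would need attack at the fully substituted C3.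

Step 14
Reactants: 16 (1R,2R,3R,4S,6E,10S)-2,3-epoxy-4-hydroxy-3,7-dimethyl-10-(propan-2-yl)cyclodec-6-en-1-yl acetate
Product: 17 (1R,2R,3R,4S,6E,10S)-1-acetoxy-2,3-epoxy-3,7-dimethyl-10-(propan-2-yl)cyclodec-6-en-4-yl 3-methylbut-2-enoate
Conditions: 3-methylbut-2-enoyl chloride, pyridine, DMAP (cat.), CH2Cl2, 0 °C to rt
Reagents that add atoms: 3-methylbut-2-enoyl chloride CC(C)=CC(=O)Cl
Why: Nucleophile-catalysed O-acylation (acylpyridinium) of the C4 hydroxyl with retention, the weak base pyridine limiting vinylketene formation and thus deconjugation of the senecioyl group.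

**Compound list**

1 | (5E)-6,10-dimethylundeca-5,9-dien-2-one ((E)-geranylacetone) | CC(=O)CC/C=C(\C)CCC=C(C)C | starting material
2 | (3S,5E)-6,10-dimethyl-3-[(phenylamino)oxy]undeca-5,9-dien-2-one | CC(=O)[C@@H](ONc1ccccc1)C/C=C(\C)CCC=C(C)C | intermediate
3 | (3S,5E)-3-hydroxy-6,10-dimethylundeca-5,9-dien-2-one | CC(=O)[C@@H](O)C/C=C(\C)CCC=C(C)C | intermediate
4 | (3S,5E)-3-(TBSO)-6,10-dimethylundeca-5,9-dien-2-one | CC(=O)[C@@H](O[Si](C)(C)C(C)(C)C)C/C=C(\C)CCC=C(C)C | intermediate
5 | ethyl (2E,4S,6E)-4-(TBSO)-3,7,11-trimethyldodeca-2,6,10-trienoate | CCOC(=O)/C=C(\C)[C@@H](O[Si](C)(C)C(C)(C)C)C/C=C(\C)CCC=C(C)C | intermediate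
6 | ethyl (2E,4S,6E,10E)-4-(TBSO)-12-hydroxy-3,7,11-trimethyldodeca-2,6,10-trienoate | CCOC(=O)/C=C(\C)[C@@H](O[Si](C)(C)C(C)(C)C)C/C=C(\C)CC/C=C(\C)CO | intermediate
7 | ethyl (2E,4S,6E,10E)-4-(TBSO)-12-[(methylsulfonyl)oxy]-3,7,11-trimethyldodeca-2,6,10-trienoate | CCOC(=O)/C=C(\C)[C@@H](O[Si](C)(C)C(C)(C)C)C/C=C(\C)CC/C=C(\C)COS(C)(=O)=O | intermediate
8 | ethyl (2E,4S,6E,10E)-4-(TBSO)-12-chloro-3,7,11-trimethyldodeca-2,6,10-trienoate | CCOC(=O)/C=C(\C)[C@@H](O[Si](C)(C)C(C)(C)C)C/C=C(\C)CC/C=C(\C)CCl | intermediate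
9 | (2E,4S,6E,10E)-4-(TBSO)-12-chloro-3,7,11-trimethyldodeca-2,6,10-trien-1-ol | OC/C=C(\C)[C@@H](O[Si](C)(C)C(C)(C)C)C/C=C(\C)CC/C=C(\C)CCl | intermediate
10 | (2R,3S,4S,6E,10E)-4-(TBSO)-12-chloro-2,3-epoxy-3,7,11-trimethyldodeca-6,10-dien-1-ol | OC[C@H]1O[C@]1(C)[C@@H](O[Si](C)(C)C(C)(C)C)C/C=C(\C)CC/C=C(\C)CCl | intermediate
11 | (2S,3S,4S,6E,10E)-4-(TBSO)-12-chloro-2,3-epoxy-3,7,11-trimethyldodeca-6,10-dienal | O=C[C@H]1O[C@]1(C)[C@@H](O[Si](C)(C)C(C)(C)C)C/C=C(\C)CC/C=C(\C)CCl | intermediate
12 | allyl(ethyl)zinc from 11: ethylzinc at C12 in place of chlorine (drawn 10E; E/Z and allyl termini interconvert) | O=C[C@H]1O[C@]1(C)[C@@H](O[Si](C)(C)C(C)(C)C)C/C=C(\C)CC/C=C(\C)C[Zn]CC | intermediate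
13 | (1R,2R,3S,4S,6E,10S)-4-(TBSO)-2,3-epoxy-3,7-dimethyl-10-(prop-1-en-2-yl)cyclodec-6-en-1-ol | O[C@H]1[C@H]2O[C@]2(C)[C@@H](O[Si](C)(C)C(C)(C)C)C/C=C(\C)CC[C@H]1C(C)=C | intermediate
14 | (1R,2R,3S,4S,6E,10S)-4-(TBSO)-2,3-epoxy-3,7-dimethyl-10-(propan-2-yl)cyclodec-6-en-1-ol | O[C@H]1[C@H]2O[C@]2(C)[C@@H](O[Si](C)(C)C(C)(C)C)C/C=C(\C)CC[C@H]1C(C)C | intermediate
15 | (1R,2R,3S,4S,6E,10S)-4-(TBSO)-2,3-epoxy-3,7-dimethyl-10-(propan-2-yl)cyclodec-6-en-1-yl acetate | CC(=O)O[C@H]1[C@H]2O[C@]2(C)[C@@H](O[Si](C)(C)C(C)(C)C)C/C=C(\C)CC[C@H]1C(C)C | intermediate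
16 | (1R,2R,3R,4S,6E,10S)-2,3-epoxy-4-hydroxy-3,7-dimethyl-10-(propan-2-yl)cyclodec-6-en-1-yl acetate | CC(=O)O[C@H]1[C@H]2O[C@]2(C)[C@@H](O)C/C=C(\C)CC[C@H]1C(C)C | intermediate
17 | (1R,2R,3R,4S,6E,10S)-1-acetoxy-2,3-epoxy-3,7-dimethyl-10-(propan-2-yl)cyclodec-6-en-4-yl 3-methylbut-2-enoate | CC(=O)O[C@H]1[C@H]2O[C@]2(C)[C@@H](OC(=O)C=C(C)C)C/C=C(\C)CC[C@H]1C(C)C | target

Total step count: 14. Longest linear sequence: 14 steps from 1.

**Steps most likely to fail**

Step 10. What may go wrong: intermolecular allylation (oligomers) competing with ring closure, and incomplete facial control at the C1 aldehyde. Fallback, setting out from 11 and coming back at 14: the ring is closed by the stoichiometric Nozaki–Hiyama route, 11 with CrCl2 (excess) in THF at high dilution, where a trivalent allylchromium adds without palladium or zinc. The product, 13 together with its C1-epimeric alcohol F1, is hydrogenated as in step 11 to 14 and the C1-epimeric isopropyl alcohol F2. The epimeric material is oxidized with Dess–Martin periodinane/NaHCO3 to the 2,3-epoxy ketone F3. F3 is reduced with Zn(BH4)2 in Et2O at −20 °C, a reagent known to chelate ketone and oxirane oxygens and give the anti epoxy alcohol, which is 14.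

Step 1. What may go wrong: enamine formation towards the methyl group, N- instead of O-attack on nitrosobenzene, and slow turnover with this hindered ketone. Fallback, auxiliary-controlled: it does not pass through 1–3, sets out from commercial (R)-4-benzyl-1,3-oxazolidin-2-one and geranyl bromide instead of 1, and comes back at 4. The oxazolidinone is acylated with (tert-butyldimethylsilyloxy)acetic acid (PivCl, Et3N, LiCl) to the glycolyl imide F4. NaHMDS in THF at −78 °C, then geranyl bromide, gives the alkylated imide F5, the electrophile entering anti to the benzyl group of the chelated Z-enolate (2S). MeNH(OMe)·HCl/AlMe3 gives the Weinreb amide F6, and MeMgBr in THF at 0 °C gives 4.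

Step 5. What may go wrong: ene oxidation at the internal allylic methylenes (C8, C5) and over-oxidation to the enal. Fallback, setting out from 5 and coming back at 6: terminal-selective bromohydrin formation with NBS in THF/H2O at 0 °C gives the 10-bromo-11-hydroxy ester F7. K2CO3 in EtOH closes the 10,11-epoxide F8, and H5IO6 in THF/Et2O cleaves it to the C10 aldehyde F9. Wittig reaction with Ph3P=C(CH3)CHO (toluene, 80 °C) gives the (10E)-enal F10, and Luche reduction (NaBH4, CeCl3·7H2O, EtOH, −20 °C) gives 6.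

**Further compounds**

F1 | step 10 | (1S,2R,3S,4S,6E,10S)-4-(TBSO)-2,3-epoxy-3,7-dimethyl-10-(prop-1-en-2-yl)cyclodec-6-en-1-ol | O[C@@H]1[C@H]2O[C@]2(C)[C@@H](O[Si](C)(C)C(C)(C)C)C/C=C(\C)CC[C@H]1C(C)=C
F2 | step 10 | (1S,2R,3S,4S,6E,10S)-4-(TBSO)-2,3-epoxy-3,7-dimethyl-10-(propan-2-yl)cyclodec-6-en-1-ol | O[C@@H]1[C@H]2O[C@]2(C)[C@@H](O[Si](C)(C)C(C)(C)C)C/C=C(\C)CC[C@H]1C(C)C
F3 | step 10 | (2S,3S,4S,6E,10S)-4-(TBSO)-2,3-epoxy-3,7-dimethyl-10-(propan-2-yl)cyclodec-6-en-1-one | O=C1[C@H]2O[C@]2(C)[C@@H](O[Si](C)(C)C(C)(C)C)C/C=C(\C)CC[C@H]1C(C)C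
F4 | step 1 | (4R)-4-benzyl-3-[(TBSO)acetyl]-1,3-oxazolidin-2-one | O=C1OC[C@@H](Cc2ccccc2)N1C(=O)CO[Si](C)(C)C(C)(C)C
F5 | step 1 | (4R)-4-benzyl-3-[(2S,4E)-2-(TBSO)-5,9-dimethyldeca-4,8-dienoyl]-1,3-oxazolidin-2-one | O=C1OC[C@@H](Cc2ccccc2)N1C(=O)[C@@H](O[Si](C)(C)C(C)(C)C)C/C=C(\C)CCC=C(C)C
F6 | step 1 | (2S,4E)-2-(TBSO)-N-methoxy-N,5,9-trimethyldeca-4,8-dienamide | CON(C)C(=O)[C@@H](O[Si](C)(C)C(C)(C)C)C/C=C(\C)CCC=C(C)C
F7 | step 5 | ethyl (2E,4S,6E)-10-bromo-4-(TBSO)-11-hydroxy-3,7,11-trimethyldodeca-2,6-dienoate (both C10 epimers) | CCOC(=O)/C=C(\C)[C@@H](O[Si](C)(C)C(C)(C)C)C/C=C(\C)CCC(Br)C(C)(C)O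
F8 | step 5 | ethyl (2E,4S,6E)-4-(TBSO)-10,11-epoxy-3,7,11-trimethyldodeca-2,6-dienoate (both C10 epimers) | CCOC(=O)/C=C(\C)[C@@H](O[Si](C)(C)C(C)(C)C)C/C=C(\C)CCC1OC1(C)C
F9 | step 5 | ethyl (2E,4S,6E)-4-(TBSO)-3,7-dimethyl-10-oxodeca-2,6-dienoate | CCOC(=O)/C=C(\C)[C@@H](O[Si](C)(C)C(C)(C)C)C/C=C(\C)CCC=O
F10 | step 5 | ethyl (2E,4S,6E,10E)-4-(TBSO)-3,7,11-trimethyl-12-oxododeca-2,6,10-trienoate | CCOC(=O)/C=C(\C)[C@@H](O[Si](C)(C)C(C)(C)C)C/C=C(\C)CC/C=C(\C)C=O
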